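**Plan**

- Ring B is numbered C1 (ether to ring A), C2 (OH), C3 (OH), C4 (ether to ring C), C5 (OH), C6 (H). The para hydroxyls at C2 and C5, flanked by oxygens at C1, C3 and C4 with hydrogen at C6, make it the hydroquinone of a trioxygenated 1,4-benzoquinone, which is the product type of a squarate–alkynol ring expansion.
- Retrosynthetic cuts, in order: the nine O–benzyl bonds and the quinone oxidation level; the ring B C4–O bond to the ring C/D phenol (C4 as chloride); the ring B C1–C2 bond, back to a 4-hydroxy-4-(aryloxyethynyl)cyclobutenone; the carbinol–alkyne bond, back to dibenzyl squarate and a lithium aryloxyacetylide made from the ring A phenol and trichloroethylene; the ring C–O–ring D ether (Ullmann coupling).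
- Forward: rings A, C and D are bought as aromatic aldehydes or a bromide and carried as benzyl ethers. Ring B is the only ring that is built (step 6) and is formed with ring A already on C1. C4 is then unmasked, chlorinated and joined to the ring C/D phenol, and one hydrogenation finishes the synthesis.
- Stereochemistry: the target has no stereocentre. The only one on the way, the carbinol carbon of the cyclobutenone, is racemic and disappears in step 6.

Key step: step 6

Remark on the chemistry: exchanging a benzyloxy group on the quinone for an aryloxy group is uphill (benzyloxide is the poorer leaving group, and an aryloxide would sooner exchange the aryl ether at C1). The C4 oxygen is therefore freed and converted to chloride before the ring C/D phenol is introduced.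

Assumption: 3,4,5-tris(benzyloxy)benzaldehyde and 5-bromobenzene-1,2,3-triol are purchased.

**Route**

Step 1
Reactants: 1 2,4,6-trihydroxybenzaldehyde
Product: 2 2,4,6-tris(benzyloxy)benzaldehyde
Conditions: BnBr (3.6 equiv), K2CO3, DMF, 70 °C
Reagents that add atoms: benzyl bromide, BrCc1ccccc1
Why: Williamson ether synthesis; the formyl group lowers the carbon nucleophilicity of the phloroglucinol ring so that all three phenoxide oxygens should be benzylated, the two chelated ortho hydroxyls needing the excess of base and the gentle heating.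

Step 2
Reactants: 2 2,4,6-tris(benzyloxy)benzaldehyde
Product: 4 2,4,6-tris(benzyloxy)phenol, via 2,4,6-tris(benzyloxy)phenyl formate 3 (not isolated)
Conditions: mCPBA, CH2Cl2, 0 °C to rt; then K2CO3 (cat.), MeOH, rt
Reagents that add atoms: mCPBA, OOC(=O)c1cccc(Cl)c1
Why: Baeyer–Villiger (Dakin-type) oxidation in which the very electron-rich aryl group migrates in preference to hydrogen, followed by methanolysis of the aryl formate.

Step 3
Reactants: 4 2,4,6-tris(benzyloxy)phenol; 5 trichloroethylene
Product: 6 1,3,5-tris(benzyloxy)-2-{[(E)-1,2-dichloroethenyl]oxy}benzene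
Conditions: K2CO3, DMF, 70 °C
Reagents that add atoms: none
Why: Base-mediated addition of a phenoxide to dichloroacetylene formed in the flask from trichloroethylene, the standard preparation of aryl 1,2-dichlorovinyl ethers; anti addition should give the E isomer, whose geometry is of no consequence later.

Step 4
Reactants: 7 squaric acid
Product: 8 3,4-bis(benzyloxy)cyclobut-3-ene-1,2-dione (dibenzyl squarate)
Conditions: BnOH (excess), toluene, reflux, Dean–Stark trap
Reagents that add atoms: benzyl alcohol, OCc1ccccc1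
Why: Azeotropic esterification of the vinylogous diacid, the usual way to dialkyl squarates.

Step 5
Reactants: 6 1,3,5-tris(benzyloxy)-2-{[(E)-1,2-dichloroethenyl]oxy}benzene; 8 dibenzyl squarate
Product: 11 2,3-bis(benzyloxy)-4-hydroxy-4-{[2,4,6-tris(benzyloxy)phenoxy]ethynyl}cyclobut-2-en-1-one (racemic), via chloroethynyl aryl ether 9 (not isolated), via lithium aryloxyacetylide 10 (not isolated)
Conditions: 6, n-BuLi (2.2 equiv), THF, −78 to −40 °C; then 8, THF, −78 °C; aq. NH4Cl
Reagents that add atoms: none
Why: Dehydrochlorination and chlorine–lithium exchange of a 1,2-dichlorovinyl ether give the lithium aryloxyacetylide, which should add 1,2 to one of the two equivalent carbonyl groups of the squarate at low temperature as other lithium acetylides do; the new carbinol centre is racemic and is erased in step 6.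

Step 6
Reactants: 11 2,3-bis(benzyloxy)-4-hydroxy-4-{[2,4,6-tris(benzyloxy)phenoxy]ethynyl}cyclobut-2-en-1-one
Product: 14 2,3-bis(benzyloxy)-5-[2,4,6-tris(benzyloxy)phenoxy]cyclohexa-2,5-diene-1,4-dione, via enynylketene 12 (not isolated), via aryl diradical 13 (not isolated)
Conditions: toluene (0.01 M, degassed), 110 °C
Reagents that add atoms: none
Why: Heating opens the cyclobutenone in a conrotatory four-electron electrocyclic reaction, the hydroxyl turning outward and the alkynyl group inward, to give (Z)-enynylketene 12; its ketene carbon (future C2) bonds to the aryloxy-bearing alkyne carbon (future C1) to give diradical 13 (phenoxyl oxygen on C2, sigma radical on C6), and transfer of the hydroxyl hydrogen from the C5 oxygen to C6 gives quinone 14. The closest known reaction is the Moore rearrangement of squarate-derived 4-alkynyl-4-hydroxycyclobutenones to 1,4-benzoquinones. Ring B closes in the six-membered mode (endo with respect to the alkyne) by forming the C1–C2 bond, the squarate supplying C2 to C5 with their oxygens and the ynol ether supplying C1 (with ring A) and C6. No stereocentre is formed, and the racemic carbinol carbon of 11 becomes the C5 carbonyl. The step needs six- over five-membered closure (bonding to the proximal alkyne carbon would give a 2-alkylidenecyclopent-4-ene-1,3-dione): an oxygen substituent on the distal alkyne carbon gives no conjugative stabilisation to the exocyclic vinyl radical of the five-membered path, unlike aryl, silyl or ester groups, while the six-membered path gains the aromatic stabilisation of 13, and the connectivity of 11 leaves no regiochemical choice for ring A (C1) and hydrogen (C6). High dilution and exclusion of oxygen should keep the diradical from intermolecular reactions, and the aryl ynol ether has no hydrogen placed for a retro-ene loss, so it should survive 110 °C.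

Step 7
Reactants: 14 2,3-bis(benzyloxy)-5-[2,4,6-tris(benzyloxy)phenoxy]cyclohexa-2,5-diene-1,4-dione
Product: 15 3-(benzyloxy)-2-hydroxy-5-[2,4,6-tris(benzyloxy)phenoxy]cyclohexa-2,5-diene-1,4-dione
Conditions: MgBr2·OEt2 (3 equiv), toluene/Et2O, rt to 40 °C; then dilute HCl
Reagents that add atoms: none
Why: Chelation-assisted debenzylation with MgBr2 (cleavage of a benzyl ether next to a carbonyl group): magnesium should bind the more Lewis-basic C5 carbonyl oxygen (it receives electron density from both the C1 aryloxy and the C3 benzyloxy group) together with the neighbouring C4 ether oxygen, and bromide removes that benzyl group because the C4 oxide is also the better leaving group (a vinylogous carboxylate of the C2 carbonyl), while the aryl ether at C1 and the aryl benzyl ethers of ring A cannot react in this way.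

Step 8
Reactants: 15 3-(benzyloxy)-2-hydroxy-5-[2,4,6-tris(benzyloxy)phenoxy]cyclohexa-2,5-diene-1,4-dione
Product: 16 3-(benzyloxy)-2-chloro-5-[2,4,6-tris(benzyloxy)phenoxy]cyclohexa-2,5-diene-1,4-dione
Conditions: (COCl)2 (1.5 equiv), DMF (5 mol %), CH2Cl2, 0 °C
Reagents that add atoms: oxalyl chloride, O=C(Cl)C(=O)Cl
Why: Conversion of a vinylogous carboxylic acid (a 2-hydroxyquinone) into the vinylogous acid chloride with the Vilsmeier reagent from oxalyl chloride and catalytic DMF, the low DMF loading and temperature sparing the electron-rich ring A.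

Step 9
Reactants: 17 3,4,5-tris(benzyloxy)benzaldehyde
Product: 18 3,5-bis(benzyloxy)-4-hydroxybenzaldehyde
Conditions: BCl3 (1.2 equiv), CH2Cl2, −78 to −20 °C; then H2O
Reagents that add atoms: none
Why: Lewis-acid ether cleavage selective for the central alkoxy group of a 3,4,5-trialkoxybenzoyl compound: the 4-oxygen is flanked by two oxygens that hold the boron, is twisted out of the ring plane and lies para to the formyl group, so it should lose its benzyl group first, as in the preparation of syringyl from 3,4,5-trimethoxy compounds.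

Step 10
Reactants: 19 5-bromobenzene-1,2,3-triol
Product: 20 5-bromo-1,2,3-tris(benzyloxy)benzene
Conditions: BnBr (3.5 equiv), K2CO3, DMF, 60 °C, argon
Reagents that add atoms: benzyl bromide, BrCc1ccccc1
Why: Williamson ether synthesis, run under argon because pyrogallols are oxidised by air in base.

Step 11
Reactants: 18 3,5-bis(benzyloxy)-4-hydroxybenzaldehyde; 20 5-bromo-1,2,3-tris(benzyloxy)benzene
Product: 21 3,5-bis(benzyloxy)-4-[3,4,5-tris(benzyloxy)phenoxy]benzaldehyde
Conditions: CuI (10 mol %), picolinic acid (20 mol %), K3PO4, DMSO, 100 °C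
Reagents that add atoms: none
Why: Ligand-accelerated Ullmann diaryl ether synthesis; the CuI/picolinic acid system is chosen because it couples phenols with two ortho substituents, and the aryl bromide has no ortho substituent.

Step 12
Reactants: 21 3,5-bis(benzyloxy)-4-[3,4,5-tris(benzyloxy)phenoxy]benzaldehyde
Product: 23 3,5-bis(benzyloxy)-4-[3,4,5-tris(benzyloxy)phenoxy]phenol, via aryl formate 22 (not isolated)
Conditions: mCPBA, CH2Cl2, 0 °C to rt; then K2CO3 (cat.), MeOH, rt
Reagents that add atoms: mCPBA, OOC(=O)c1cccc(Cl)c1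
Why: Baeyer–Villiger (Dakin-type) oxidation of an electron-rich benzaldehyde followed by methanolysis of the formate, as used for 3,4,5-trialkoxyphenols.

Step 13
Reactants: 16 3-(benzyloxy)-2-chloro-5-[2,4,6-tris(benzyloxy)phenoxy]cyclohexa-2,5-diene-1,4-dione; 23 3,5-bis(benzyloxy)-4-[3,4,5-tris(benzyloxy)phenoxy]phenol
Product: 24 3-(benzyloxy)-2-{3,5-bis(benzyloxy)-4-[3,4,5-tris(benzyloxy)phenoxy]phenoxy}-5-[2,4,6-tris(benzyloxy)phenoxy]cyclohexa-2,5-diene-1,4-dione
Conditions: 23 (1.0 equiv), K2CO3 (1.1 equiv), MeCN, 0 °C to rt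
Reagents that add atoms: none
Why: Addition–elimination of a phenoxide on a chloroquinone, the standard route to aryloxyquinones: C4 carries the only halide, lies β to the less deactivated C2 carbonyl, and chloride leaves far more readily than the aryloxide at C1 or the benzyloxide at C3, so one equivalent of phenol at low temperature should react only there.

Step 14
Reactants: 24 3-(benzyloxy)-2-{3,5-bis(benzyloxy)-4-[3,4,5-tris(benzyloxy)phenoxy]phenoxy}-5-[2,4,6-tris(benzyloxy)phenoxy]cyclohexa-2,5-diene-1,4-dione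
Product: 26 3-[3,5-dihydroxy-4-(3,4,5-trihydroxyphenoxy)phenoxy]-6-(2,4,6-trihydroxyphenoxy)benzene-1,2,4-triol, via nonabenzyl hydroquinone 25 (not isolated)
Conditions: H2 (1 atm), Pd/C (10% Pd), THF/MeOH, rt; filtration and evaporation under argon
Reagents that add atoms: none
Why: Catalytic hydrogenation reduces the quinone to the hydroquinone and hydrogenolyses all nine benzyl ethers while diaryl ether bonds are inert; the product is handled under argon because hydroxyhydroquinones are oxidised by air.

**Compound list**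

1 | 2,4,6-trihydroxybenzaldehyde | O=Cc1c(O)cc(O)cc1O | starting material
2 | 2,4,6-tris(benzyloxy)benzaldehyde | O=Cc1c(OCc2ccccc2)cc(OCc2ccccc2)cc1OCc1ccccc1 | intermediate
3 | 2,4,6-tris(benzyloxy)phenyl formate (not isolated) | O=COc1c(OCc2ccccc2)cc(OCc2ccccc2)cc1OCc1ccccc1 | intermediate
4 | 2,4,6-tris(benzyloxy)phenol | Oc1c(OCc2ccccc2)cc(OCc2ccccc2)cc1OCc1ccccc1 | intermediate
5 | trichloroethylene | ClC=C(Cl)Cl | starting material
6 | 1,3,5-tris(benzyloxy)-2-{[(E)-1,2-dichloroethenyl]oxy}benzene | Cl/C=C(/Cl)Oc1c(OCc2ccccc2)cc(OCc2ccccc2)cc1OCc1ccccc1 | intermediate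
7 | squaric acid | OC1=C(O)C(=O)C1=O | starting material
8 | 3,4-bis(benzyloxy)cyclobut-3-ene-1,2-dione (dibenzyl squarate) | O=C1C(=O)C(OCc2ccccc2)=C1OCc1ccccc1 | intermediate
9 | 1,3,5-tris(benzyloxy)-2-[(chloroethynyl)oxy]benzene (not isolated) | ClC#COc1c(OCc2ccccc2)cc(OCc2ccccc2)cc1OCc1ccccc1 | intermediate
10 | lithium [2,4,6-tris(benzyloxy)phenoxy]acetylide (not isolated) | [Li]C#COc1c(OCc2ccccc2)cc(OCc2ccccc2)cc1OCc1ccccc1 | intermediate
11 | 2,3-bis(benzyloxy)-4-hydroxy-4-{[2,4,6-tris(benzyloxy)phenoxy]ethynyl}cyclobut-2-en-1-one (racemic) | O=C1C(OCc2ccccc2)=C(OCc2ccccc2)C1(O)C#COc1c(OCc2ccccc2)cc(OCc2ccccc2)cc1OCc1ccccc1 | intermediate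
12 | (3Z)-2,3-bis(benzyloxy)-4-hydroxy-6-[2,4,6-tris(benzyloxy)phenoxy]hexa-1,3-dien-5-yn-1-one (enynylketene, not isolated) | O=C=C(OCc1ccccc1)/C(OCc1ccccc1)=C(/O)C#COc1c(OCc2ccccc2)cc(OCc2ccccc2)cc1OCc1ccccc1 | intermediate
13 | ring B diradical: phenoxyl oxygen on C2, sigma radical on C6, hydroxyl on C5 (not isolated) | [O]C1=C(Oc2c(OCc3ccccc3)cc(OCc3ccccc3)cc2OCc2ccccc2)[C]=C(O)C(OCc2ccccc2)=C1OCc1ccccc1 | intermediate
14 | 2,3-bis(benzyloxy)-5-[2,4,6-tris(benzyloxy)phenoxy]cyclohexa-2,5-diene-1,4-dione | O=C1C(OCc2ccccc2)=C(OCc2ccccc2)C(=O)C=C1Oc1c(OCc2ccccc2)cc(OCc2ccccc2)cc1OCc1ccccc1 | intermediate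
15 | 3-(benzyloxy)-2-hydroxy-5-[2,4,6-tris(benzyloxy)phenoxy]cyclohexa-2,5-diene-1,4-dione | O=C1C(OCc2ccccc2)=C(O)C(=O)C=C1Oc1c(OCc2ccccc2)cc(OCc2ccccc2)cc1OCc1ccccc1 | intermediate
16 | 3-(benzyloxy)-2-chloro-5-[2,4,6-tris(benzyloxy)phenoxy]cyclohexa-2,5-diene-1,4-dione | O=C1C(OCc2ccccc2)=C(Cl)C(=O)C=C1Oc1c(OCc2ccccc2)cc(OCc2ccccc2)cc1OCc1ccccc1 | intermediate
17 | 3,4,5-tris(benzyloxy)benzaldehyde | O=Cc1cc(OCc2ccccc2)c(OCc2ccccc2)c(OCc2ccccc2)c1 | starting material
18 | 3,5-bis(benzyloxy)-4-hydroxybenzaldehyde | O=Cc1cc(OCc2ccccc2)c(O)c(OCc2ccccc2)c1 | intermediate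
19 | 5-bromobenzene-1,2,3-triol | Oc1cc(Br)cc(O)c1O | starting material
20 | 5-bromo-1,2,3-tris(benzyloxy)benzene | Brc1cc(OCc2ccccc2)c(OCc2ccccc2)c(OCc2ccccc2)c1 | intermediate
21 | 3,5-bis(benzyloxy)-4-[3,4,5-tris(benzyloxy)phenoxy]benzaldehyde | O=Cc1cc(OCc2ccccc2)c(Oc2cc(OCc3ccccc3)c(OCc3ccccc3)c(OCc3ccccc3)c2)c(OCc2ccccc2)c1 | intermediate
22 | 3,5-bis(benzyloxy)-4-[3,4,5-tris(benzyloxy)phenoxy]phenyl formate (not isolated) | O=COc1cc(OCc2ccccc2)c(Oc2cc(OCc3ccccc3)c(OCc3ccccc3)c(OCc3ccccc3)c2)c(OCc2ccccc2)c1 | intermediate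
23 | 3,5-bis(benzyloxy)-4-[3,4,5-tris(benzyloxy)phenoxy]phenol | Oc1cc(OCc2ccccc2)c(Oc2cc(OCc3ccccc3)c(OCc3ccccc3)c(OCc3ccccc3)c2)c(OCc2ccccc2)c1 | intermediate
24 | 3-(benzyloxy)-2-{3,5-bis(benzyloxy)-4-[3,4,5-tris(benzyloxy)phenoxy]phenoxy}-5-[2,4,6-tris(benzyloxy)phenoxy]cyclohexa-2,5-diene-1,4-dione | O=C1C(OCc2ccccc2)=C(Oc2cc(OCc3ccccc3)c(Oc3cc(OCc4ccccc4)c(OCc4ccccc4)c(OCc4ccccc4)c3)c(OCc3ccccc3)c2)C(=O)C=C1Oc1c(OCc2ccccc2)cc(OCc2ccccc2)cc1OCc1ccccc1 | intermediate
25 | 3-(benzyloxy)-2-{3,5-bis(benzyloxy)-4-[3,4,5-tris(benzyloxy)phenoxy]phenoxy}-5-[2,4,6-tris(benzyloxy)phenoxy]benzene-1,4-diol (not isolated) | Oc1c(OCc2ccccc2)c(Oc2cc(OCc3ccccc3)c(Oc3cc(OCc4ccccc4)c(OCc4ccccc4)c(OCc4ccccc4)c3)c(OCc3ccccc3)c2)c(O)cc1Oc1c(OCc2ccccc2)cc(OCc2ccccc2)cc1OCc1ccccc1 | intermediate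
26 | 3-[3,5-dihydroxy-4-(3,4,5-trihydroxyphenoxy)phenoxy]-6-(2,4,6-trihydroxyphenoxy)benzene-1,2,4-triol | Oc1cc(O)c(Oc2cc(O)c(Oc3cc(O)c(Oc4cc(O)c(O)c(O)c4)c(O)c3)c(O)c2O)c(O)c1 | target

**Count**

Total steps: 14. Longest linear sequence: 9 steps (steps 1, 2, 3, 5, 6, 7, 8, 13, 14).

**Steps most likely to fail**

1. Step 7. Bromide may remove the benzyl group from the C3 oxygen as well as, or instead of, the C4 one (poor site selectivity between two neighbouring vinylogous benzyl esters), or both groups may be lost. The fallback builds the difference into the four-membered ring; it sets out from 8 (with acetylide 10 made from 6 as in step 5) and comes back at 15. One equivalent of pyrrolidine displaces one benzyloxy group of 8 at room temperature to give 3-(benzyloxy)-4-(pyrrolidin-1-yl)cyclobut-3-ene-1,2-dione F1. Acetylide 10 should add to the carbonyl next to the amine-bearing carbon, because the other carbonyl is a vinylogous amide, giving racemic 2-(benzyloxy)-4-hydroxy-3-(pyrrolidin-1-yl)-4-{[2,4,6-tris(benzyloxy)phenoxy]ethynyl}cyclobut-2-en-1-one F2. Thermolysis in toluene or xylene then gives 3-(benzyloxy)-2-(pyrrolidin-1-yl)-5-[2,4,6-tris(benzyloxy)phenoxy]cyclohexa-2,5-diene-1,4-dione F3, with nitrogen fixed on C4 by construction. Dilute aqueous HCl in THF hydrolyses the vinylogous amide (protonation at the C2 carbonyl, water at C4) to 15.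

2. Step 6. The ketene may close onto the proximal alkyne carbon (five-membered ring, alkylidenecyclopentenedione), or the ynol ether may decompose before the ring opens. The fallback keeps a squarate ring expansion for ring B but makes the ring A ether afterwards; it sets out from 8 and comes back at 14, using phenol 4 in its last operation. Ethynylmagnesium bromide adds to 8 to give racemic 2,3-bis(benzyloxy)-4-ethynyl-4-hydroxycyclobut-2-en-1-one F4. Heating in toluene gives 2,3-bis(benzyloxy)cyclohexa-2,5-diene-1,4-dione F5, the best-precedented case of this rearrangement. Bromine adds across the unsubstituted double bond to give racemic trans-2,3-bis(benzyloxy)-5,6-dibromocyclohex-2-ene-1,4-dione F6, and triethylamine in the same flask eliminates HBr to give 2,3-bis(benzyloxy)-5-bromocyclohexa-2,5-diene-1,4-dione F7. Phenol 4 with K2CO3 in MeCN displaces the bromide to give 14.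

3. Step 11. Carbon–oxygen coupling of a phenoxide that has two ortho substituents and a para formyl group may be sluggish, so that reduction of the aryl bromide takes over. The fallback inverts the polarity of ring D; it sets out from 20 and comes back at 21, using phenol 18. Bromine–lithium exchange of 20 with n-BuLi at −78 °C, B(OiPr)3 and acidic work-up give [3,4,5-tris(benzyloxy)phenyl]boronic acid F8. Chan–Lam–Evans coupling of F8 with 18 (Cu(OAc)2, pyridine, 4 Å molecular sieves, air, CH2Cl2, rt), a method that tolerates doubly ortho-substituted phenols, gives 21.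

**Further compounds**

F1 | step 7 | 3-(benzyloxy)-4-(pyrrolidin-1-yl)cyclobut-3-ene-1,2-dione | O=C1C(=O)C(N2CCCC2)=C1OCc1ccccc1
F2 | step 7 | 2-(benzyloxy)-4-hydroxy-3-(pyrrolidin-1-yl)-4-{[2,4,6-tris(benzyloxy)phenoxy]ethynyl}cyclobut-2-en-1-one (racemic) | O=C1C(OCc2ccccc2)=C(N2CCCC2)C1(O)C#COc1c(OCc2ccccc2)cc(OCc2ccccc2)cc1OCc1ccccc1
F3 | step 7 | 3-(benzyloxy)-2-(pyrrolidin-1-yl)-5-[2,4,6-tris(benzyloxy)phenoxy]cyclohexa-2,5-diene-1,4-dione | O=C1C(OCc2ccccc2)=C(N2CCCC2)C(=O)C=C1Oc1c(OCc2ccccc2)cc(OCc2ccccc2)cc1OCc1ccccc1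
F4 | step 6 | 2,3-bis(benzyloxy)-4-ethynyl-4-hydroxycyclobut-2-en-1-one (racemic) | O=C1C(OCc2ccccc2)=C(OCc2ccccc2)C1(O)C#C
F5 | step 6 | 2,3-bis(benzyloxy)cyclohexa-2,5-diene-1,4-dione | O=C1C=CC(=O)C(OCc2ccccc2)=C1OCc1ccccc1
F6 | step 6 | trans-2,3-bis(benzyloxy)-5,6-dibromocyclohex-2-ene-1,4-dione (racemic, one enantiomer drawn) | O=C1C(OCc2ccccc2)=C(OCc2ccccc2)C(=O)[C@H](Br)[C@H]1Br
F7 | step 6 | 2,3-bis(benzyloxy)-5-bromocyclohexa-2,5-diene-1,4-dione | O=C1C=C(Br)C(=O)C(OCc2ccccc2)=C1OCc1ccccc1
F8 | step 11 | [3,4,5-tris(benzyloxy)phenyl]boronic acid | OB(O)c1cc(OCc2ccccc2)c(OCc2ccccc2)c(OCc2ccccc2)c1
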